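Ring A of the flavone is disconnected across C4a–C5 and C8–C8a. The C5–C6–C7–C8 edge (OH, CH3, OH, OCH3) maps onto the carbon chain of methyl 4-methoxy-2-methyl-3-oxobutanoate, so its 1,3-bis(silyloxy)diene delivers all four substituents. C4a and C8a come from a bromo-ynone that already carries the C4 carbonyl and the methoxylated C3. One Diels–Alder/aromatisation step thus builds ring A fully substituted and leaves bromine on C8a as the only site for O1. Aroylation at C3, copper-catalysed closure of ring C and debenzylation finish the synthesis. Ring A atoms are given flavone numbers throughout.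

Key step: step 6

Remark: the double-bond geometries of 3 and 4 and the relative configuration of the two transient stereocentres of 9 do not matter, because all of these atoms end up sp2 in ring A; 4 is drawn as its (1Z,3Z) isomer, and 5 and 6 are taken as purchasable reagents.

Step 1
Reactants: 1 methyl 4-methoxy-3-oxobutanoate
Product: 2 methyl 4-methoxy-2-methyl-3-oxobutanoate (racemic)
Conditions: MeI (1.05 equiv), K2CO3, acetone, reflux
Reagents that add atoms: iodomethane, CI
Why: Acetoacetic ester alkylation at the doubly activated C2 methylene should stop at monomethylation with one equivalent of iodomethane, and the new stereocentre is racemic and disappears on enolisation in step 2.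

Step 2
Reactants: 2 methyl 4-methoxy-2-methyl-3-oxobutanoate
Product: 3 methyl 4-methoxy-2-methyl-3-(trimethylsilyloxy)but-2-enoate (E/Z mixture)
Conditions: Me3SiCl, Et3N, toluene, rt
Reagents that add atoms: chlorotrimethylsilane, C[Si](C)(C)Cl
Why: Silyl enol ether formation under soft enolisation takes place towards C2, the position between the two carbonyl groups, and gives the conjugated enol ether needed for γ-deprotonation.

Step 3
Reactants: 3 methyl 4-methoxy-2-methyl-3-(trimethylsilyloxy)but-2-enoate
Product: 4 (1Z,3Z)-1,4-dimethoxy-2-methyl-1,3-bis(trimethylsilyloxy)buta-1,3-diene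
Conditions: LiN(i-Pr)2 (1.2 equiv), THF, −78 °C; then Me3SiCl, −78 °C → rt
Reagents that add atoms: chlorotrimethylsilane, C[Si](C)(C)Cl
Why: γ-Deprotonation of the vinylogous ester at the methoxymethyl carbon and O-silylation of the dienolate is the standard second stage of 1-alkoxy-1,3-bis(silyloxy)diene (Chan-type diene) synthesis.

Step 4
Reactants: 5 lithium (trimethylsilyl)acetylide; 6 N,2-dimethoxy-N-methylacetamide
Product: 7 1-methoxy-4-(trimethylsilyl)but-3-yn-2-one
Conditions: THF, −78 → 0 °C; then cold 1 M HCl
Reagents that add atoms: none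
Why: Weinreb ketone synthesis gives single addition because the chelated tetrahedral adduct persists until the acidic quench, and it avoids a Lewis-acid acylation in which an α-alkoxy acyl chloride is prone to lose carbon monoxide.

Step 5
Reactants: 7 1-methoxy-4-(trimethylsilyl)but-3-yn-2-one
Product: 8 4-bromo-1-methoxybut-3-yn-2-one
Conditions: NBS, AgNO3 (10 mol %), acetone, rt, dark
Reagents that add atoms: N-bromosuccinimide, O=C1CCC(=O)N1Br
Why: AgNO3-catalysed bromodesilylation of a silylalkyne with NBS runs through an alkynylsilver intermediate (RC≡CAg) and is routine for alkynes conjugated to a carbonyl group.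

Step 6
Reactants: 4 (1Z,3Z)-1,4-dimethoxy-2-methyl-1,3-bis(trimethylsilyloxy)buta-1,3-diene; 8 4-bromo-1-methoxybut-3-yn-2-one
Product: 10 1-(2-bromo-4,6-dihydroxy-3-methoxy-5-methylphenyl)-2-methoxyethan-1-one, via cyclohexa-1,4-diene cycloadduct 9 (not isolated)
Conditions: toluene, −20 °C → rt; then 1 M HCl, THF, rt
Reagents that add atoms: none
Why: The electron-rich diene 4 adds to the electron-poor alkyne of 8 in a normal-demand Diels–Alder reaction (concerted but asynchronous, or Mukaiyama–Michael addition followed by closure of the allenolate onto the ketene acetal carbon), forming C8–C8a and C4a–C5 and giving the 1,4-cyclohexadiene 9. Dilute acid then cleaves both O–Si bonds, the C5 hemiketal expels methanol, and the resulting dienone tautomerises through the C8 hydrogen to the resorcinol, with bromine left on C8a. The closest known reaction is the benzannulation of 1-alkoxy-1,3-bis(silyloxy)dienes with acetylenic ketones and esters, and 1-bromoalkynes bearing a carbonyl group are established 2π partners. Ring A closes as a [4+2] cycloaddition that joins a four-carbon unit (C5 to C8) to a two-carbon unit (C4a, C8a). No stereocentre survives, since the two formed in 9 are lost on aromatisation. The step needs one regiochemical outcome, which the substrates secure: the diene terminus C8 carries the largest HOMO coefficient because the three oxygen donors on C5 and C7 all push electron density towards it, the bromine-bearing β-carbon of the ynone carries the largest LUMO coefficient, and the 8-methoxy group cannot be lost because C5 has no hydrogen and only C5 carries a leaving group that aromatisation can use.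

Step 7
Reactants: 10 1-(2-bromo-4,6-dihydroxy-3-methoxy-5-methylphenyl)-2-methoxyethan-1-one
Product: 11 1-[4,6-bis(benzyloxy)-2-bromo-3-methoxy-5-methylphenyl]-2-methoxyethan-1-one
Conditions: BnBr (2.5 equiv), K2CO3, DMF, 60 °C
Reagents that add atoms: benzyl bromide, BrCc1ccccc1
Why: Williamson ether synthesis in DMF should alkylate both the free C7 phenol and the hydrogen-bonded C5 phenol, while carbonate is too weak a base to enolise the ketone.

Step 8
Reactants: 11 1-[4,6-bis(benzyloxy)-2-bromo-3-methoxy-5-methylphenyl]-2-methoxyethan-1-one; 12 4-methoxybenzoyl chloride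
Product: 13 1-[4,6-bis(benzyloxy)-2-bromo-3-methoxy-5-methylphenyl]-2-methoxy-3-(4-methoxyphenyl)propane-1,3-dione (racemic, in equilibrium with its enols)
Conditions: LiN(SiMe3)2 (2.1 equiv), toluene, 0 °C; then 12, 0 °C → rt; 1 M HCl
Reagents that add atoms: none
Why: Claisen-type C-acylation of the methoxy-chelated lithium enolate by the aroyl chloride is favoured in a non-polar solvent, and the second equivalent of base holds the more acidic 1,3-diketone as its enolate so that it cannot quench unreacted ketone enolate.

Step 9
Reactants: 13 1-[4,6-bis(benzyloxy)-2-bromo-3-methoxy-5-methylphenyl]-2-methoxy-3-(4-methoxyphenyl)propane-1,3-dione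
Product: 14 5,7-bis(benzyloxy)-3,8-dimethoxy-2-(4-methoxyphenyl)-6-methyl-4H-chromen-4-one
Conditions: CuI (10 mol %), 1,10-phenanthroline (20 mol %), K2CO3, DMF, 100 °C
Reagents that add atoms: none
Why: Intramolecular Ullmann-type O-arylation under monovalent copper catalysis joins the enolate oxygen on the anisoyl carbon to C8a with loss of bromide, a known way from 1-(2-bromoaryl)-1,3-diketones to flavones, and C-arylation cannot compete because it would close a four-membered ring.

Step 10
Reactants: 14 5,7-bis(benzyloxy)-3,8-dimethoxy-2-(4-methoxyphenyl)-6-methyl-4H-chromen-4-one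
Product: 15 5,7-dihydroxy-3,8-dimethoxy-2-(4-methoxyphenyl)-6-methyl-4H-chromen-4-one
Conditions: H2 (1 atm), 10% Pd/C, EtOAc–MeOH, rt
Reagents that add atoms: none
Why: Catalytic hydrogenolysis cleaves the two benzyl aryl ethers selectively and should leave the three methyl ethers and the tetrasubstituted C2=C3 bond of the 3-methoxyflavone untouched.

Compound list
1 | methyl 4-methoxy-3-oxobutanoate | COCC(=O)CC(=O)OC | starting material
2 | methyl 4-methoxy-2-methyl-3-oxobutanoate (racemic) | COCC(=O)C(C)C(=O)OC | intermediate
3 | methyl 4-methoxy-2-methyl-3-(trimethylsilyloxy)but-2-enoate (E/Z mixture) | COCC(O[Si](C)(C)C)=C(C)C(=O)OC | intermediate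
4 | (1Z,3Z)-1,4-dimethoxy-2-methyl-1,3-bis(trimethylsilyloxy)buta-1,3-diene | CO/C=C(\O[Si](C)(C)C)/C(C)=C(/OC)O[Si](C)(C)C | intermediate
5 | lithium (trimethylsilyl)acetylide | [Li]C#C[Si](C)(C)C | starting material
6 | N,2-dimethoxy-N-methylacetamide | COCC(=O)N(C)OC | starting material
7 | 1-methoxy-4-(trimethylsilyl)but-3-yn-2-one | COCC(=O)C#C[Si](C)(C)C | intermediate
8 | 4-bromo-1-methoxybut-3-yn-2-one | COCC(=O)C#CBr | intermediate
9 | 1-[2-bromo-3,6-dimethoxy-5-methyl-4,6-bis(trimethylsilyloxy)cyclohexa-1,4-dien-1-yl]-2-methoxyethan-1-one (diastereomer mixture, not isolated) | COCC(=O)C1=C(Br)C(OC)C(O[Si](C)(C)C)=C(C)C1(OC)O[Si](C)(C)C | intermediate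
10 | 1-(2-bromo-4,6-dihydroxy-3-methoxy-5-methylphenyl)-2-methoxyethan-1-one | COCC(=O)c1c(O)c(C)c(O)c(OC)c1Br | intermediate
11 | 1-[4,6-bis(benzyloxy)-2-bromo-3-methoxy-5-methylphenyl]-2-methoxyethan-1-one | COCC(=O)c1c(OCc2ccccc2)c(C)c(OCc2ccccc2)c(OC)c1Br | intermediate
12 | 4-methoxybenzoyl chloride | COc1ccc(C(=O)Cl)cc1 | starting material
13 | 1-[4,6-bis(benzyloxy)-2-bromo-3-methoxy-5-methylphenyl]-2-methoxy-3-(4-methoxyphenyl)propane-1,3-dione (racemic) | COc1ccc(C(=O)C(OC)C(=O)c2c(OCc3ccccc3)c(C)c(OCc3ccccc3)c(OC)c2Br)cc1 | intermediate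
14 | 5,7-bis(benzyloxy)-3,8-dimethoxy-2-(4-methoxyphenyl)-6-methyl-4H-chromen-4-one | COc1ccc(-c2oc3c(OC)c(OCc4ccccc4)c(C)c(OCc4ccccc4)c3c(=O)c2OC)cc1 | intermediate
15 | 5,7-dihydroxy-3,8-dimethoxy-2-(4-methoxyphenyl)-6-methyl-4H-chromen-4-one | COc1ccc(-c2oc3c(OC)c(O)c(C)c(O)c3c(=O)c2OC)cc1 | target

Total step count: 10 steps.
Longest linear sequence: 8 steps (steps 1, 2, 3, 6, 7, 8, 9 and 10, from compound 1).

Steps most likely to fail

Step 6. The nucleophilic diene may attack the bromine atom of 8 (halophilic transfer), or add at C8a and expel bromide, so that the alkyne is consumed by substitution and not by cycloaddition. The β-bromo-enone unit of 9 may also be solvolysed before the ring aromatises. The fallback carries no halogen through the cycloaddition and brominates afterwards. Setting out from 6, addition of HC≡CMgBr (THF, 0 °C, acidic quench) should give 1-methoxybut-3-yn-2-one F1. Its Diels–Alder addition to diene 4 (toluene, rt) should give the halogen-free cycloadduct 1-[3,6-dimethoxy-5-methyl-4,6-bis(trimethylsilyloxy)cyclohexa-1,4-dien-1-yl]-2-methoxyethan-1-one F2. The same acid work-up should aromatise this to 1-(2,4-dihydroxy-5-methoxy-3-methylphenyl)-2-methoxyethan-1-one F3. Benzylation as in step 7 should give 1-[2,4-bis(benzyloxy)-5-methoxy-3-methylphenyl]-2-methoxyethan-1-one F4. Electrophilic bromination (NBS, MeCN, rt, dark) at the one remaining ring position, ortho to the methoxy group and para to the methyl group, should bring the route back at 11.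

Step 8. O-acylation of the enolate to an enol ester, or a second acylation, may compete with C-acylation at the hindered, methoxy-bearing carbon. The fallback builds the C2–C3 bond at the alcohol oxidation level. Setting out from 11, aldol addition of its lithium enolate (LiN(SiMe3)2, THF, −78 °C) to 4-methoxybenzaldehyde should give 1-[4,6-bis(benzyloxy)-2-bromo-3-methoxy-5-methylphenyl]-3-hydroxy-2-methoxy-3-(4-methoxyphenyl)propan-1-one F5 as a mixture of diastereomers. Oxidation with Dess–Martin periodinane (CH2Cl2, rt) should bring the route back at 13.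

Step 9. Insertion of copper into the C8a–Br bond, which is flanked by the 8-methoxy group and the acyl group on an electron-rich ring, may be slow. Protodebromination or carbonate-induced retro-Claisen cleavage of the diketone could then overtake ring closure. The fallback installs O1 as a phenol first and closes ring C by condensation. Setting out from 11, Pd-catalysed hydroxylation (Pd2(dba)3, t-BuXPhos, KOH, dioxane–H2O, 100 °C) should give 1-[4,6-bis(benzyloxy)-2-hydroxy-3-methoxy-5-methylphenyl]-2-methoxyethan-1-one F6. O-Aroylation with 12 (pyridine, rt) should give 3,5-bis(benzyloxy)-6-methoxy-2-(methoxyacetyl)-4-methylphenyl 4-methoxybenzoate F7. Baker–Venkataraman rearrangement (KOH, pyridine, 50 °C) should give 1-[4,6-bis(benzyloxy)-2-hydroxy-3-methoxy-5-methylphenyl]-2-methoxy-3-(4-methoxyphenyl)propane-1,3-dione F8. Acid-catalysed cyclodehydration (p-TsOH·H2O, toluene, 80 °C) should bring the route back at 14.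

Further compounds
F1 | step 6 | 1-methoxybut-3-yn-2-one | COCC(=O)C#C
F2 | step 6 | 1-[3,6-dimethoxy-5-methyl-4,6-bis(trimethylsilyloxy)cyclohexa-1,4-dien-1-yl]-2-methoxyethan-1-one (diastereomer mixture) | COCC(=O)C1=CC(OC)C(O[Si](C)(C)C)=C(C)C1(OC)O[Si](C)(C)C
F3 | step 6 | 1-(2,4-dihydroxy-5-methoxy-3-methylphenyl)-2-methoxyethan-1-one | COCC(=O)c1cc(OC)c(O)c(C)c1O
F4 | step 6 | 1-[2,4-bis(benzyloxy)-5-methoxy-3-methylphenyl]-2-methoxyethan-1-one | COCC(=O)c1cc(OC)c(OCc2ccccc2)c(C)c1OCc1ccccc1
F5 | step 8 | 1-[4,6-bis(benzyloxy)-2-bromo-3-methoxy-5-methylphenyl]-3-hydroxy-2-methoxy-3-(4-methoxyphenyl)propan-1-one (diastereomer mixture) | COc1ccc(C(O)C(OC)C(=O)c2c(OCc3ccccc3)c(C)c(OCc3ccccc3)c(OC)c2Br)cc1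
F6 | step 9 | 1-[4,6-bis(benzyloxy)-2-hydroxy-3-methoxy-5-methylphenyl]-2-methoxyethan-1-one | COCC(=O)c1c(O)c(OC)c(OCc2ccccc2)c(C)c1OCc1ccccc1
F7 | step 9 | 3,5-bis(benzyloxy)-6-methoxy-2-(methoxyacetyl)-4-methylphenyl 4-methoxybenzoate | COCC(=O)c1c(OC(=O)c2ccc(OC)cc2)c(OC)c(OCc2ccccc2)c(C)c1OCc1ccccc1
F8 | step 9 | 1-[4,6-bis(benzyloxy)-2-hydroxy-3-methoxy-5-methylphenyl]-2-methoxy-3-(4-methoxyphenyl)propane-1,3-dione | COc1ccc(C(=O)C(OC)C(=O)c2c(O)c(OC)c(OCc3ccccc3)c(C)c2OCc2ccccc2)cc1
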